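A mean rate read off a curve says when a charge has been turned over, and the pitfall is to read that as how much of the charge arrives as target. You asked for a quick number, with the hunch that the warmest flask wins.

| flask | starting material | second substrate | free enzyme | temperature | remark | time |
|---|---|---|---|---|---|---|
| south-east | 11 mM | 22 mM | 2.2 µM | −19 °C | run made earlier |  |
| north-west | 11 mM | 22 mM | 9 µM | 22 °C | run made earlier |  |
| west | 5.5 mM | 22 mM | 4.5 µM | −19 °C | run made earlier |  |
| delta | 11 mM | 22.0 mM | 4.5 µM | −13 °C |  | 20 h |
| alpha | 11 mM | 22.0 mM | 4.5 µM | 12 °C |  | 20 h |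
| beta | 11 mM | 22.0 mM | 4.5 µM | −38 °C |  | 20 h |
| zeta | 11 mM | 22.0 mM | 4.5 µM | 37 °C |  | 20 h |

| run | time / h | target / % | starting material / % |
|---|---|---|---|
| south-east | 1.50 | 0 | 101 |
| south-east | 2.50 | 1 | 99 |
| south-east | 4.00 | 2 | 98 |
| south-east | 8.00 | 1 | 98 |
| south-east | 12.0 | 3 | 100 |
| south-east | 20.0 | 3 | 97 |
| north-west | 0.250 | 9 | 93 |
| north-west | 0.667 | 23 | 75 |
| north-west | 1.33 | 39 | 59 |
| north-west | 2.00 | 55 | 42 |
| north-west | 2.50 | 70 | 31 |
| north-west | 4.00 | 89 | 9 |
| west | 4.00 | 5 | 95 |
| west | 8.00 | 5 | 96 |
| west | 12.0 | 9 | 92 |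
| west | 15.0 | 10 | 92 |
| west | 20.0 | 10 | 88 |

(readings scatter by 1.5 percentage points)

- the earlier runs were read with a standard deviation of 1.5 percentage points

- the flask that comes out highest in amount of target, in percent of the starting material charged, or "all alike" when all lie within 1.5 percentage points (delta / alpha / beta / zeta / all alike)
- target at the end, in percent of the starting material charged, delta
- target at the end, in percent of the starting material charged, alpha
- target at the end, in percent of the starting material charged, beta
- target at the end, in percent of the starting material charged, zeta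

I replaced each curve by its mean turnover, the target made per enzyme per hour over a run. These are readings and carry their scatter:

west, −19 °C: s = 6.11 h⁻¹

north-west, 22 °C: s = 272 h⁻¹

The north-west mean up to 2.00 h was 336 h⁻¹, higher than the longer mean, so the flat line erred by 23.5 % there. I kept the longer mean, since alpha was to be read late on its curve.

The two means gave a doubling step, the warming that doubles s, of 7.49 K. From it I carried the run-out time, the time in which a flask at its mean turnover makes target equal to its charge:

t_out = c(starting material) / (s · c(free enzyme))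

alpha: s = 108 h⁻¹, t_out = 22.7 h

alpha: target ≈ t / t_out = 88.2 %

For zeta the same line gave 2.24 h, so I expected zeta to be through its charge early and alpha to fall just short.

The forecast named zeta, with delta 10 %, alpha 92 %, beta 0.7 % and zeta 96 %: "the reaction finishes within hours unless the enzyme dies". Its alpha stood higher than mine.

The flasks gave delta 13.9 %, alpha 89.6 %, beta 0.480 % and zeta 82.1 %, so alpha came out highest.

    free enzyme → unfolded enzyme (k = 9.84 × 10⁻⁷ s⁻¹, Ea = 246 kJ mol⁻¹)
    starting material + free enzyme ⇌ complex A (K = 65.7 L mol⁻¹, k = 1910 L mol⁻¹ s⁻¹, Ea = 42.0 kJ mol⁻¹, ΔH = −26.0 kJ mol⁻¹)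
    complex A → free enzyme + target (k = 1.67 s⁻¹, Ea = 74.0 kJ mol⁻¹)
    second substrate + free enzyme ⇌ complex B (K = 110 L mol⁻¹, k = 1460 L mol⁻¹ s⁻¹, Ea = 39.0 kJ mol⁻¹, ΔH = 13.0 kJ mol⁻¹)
    complex B → free enzyme + second product (k = 1.41 s⁻¹, Ea = 65.0 kJ mol⁻¹)
    starting material → uncatalysed product (k = 4.34 × 10⁻⁵ s⁻¹, Ea = 91.0 kJ mol⁻¹)
    (constants at 37 °C)

Alpha's target lay 1.4 points above my ratio, with 4.86 % of its starting material still free at 20.0 h. Zeta held 17.9 % uncatalysed product beside 82.1 % target, and its starting material stood at 0 %. The neighbouring flask is alpha read at 3.0 d, where t / t_out = 3.17, above one, so the charge should have run out. It had: starting material stood at 0 %, with uncatalysed product at 5.71 % and target at 94.3 %.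

The numbers in the tables were generated by integration for substances that don't exist; noise was put on by code.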